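**Plan**

1. Retrosynthesis: the ester and the C-methyl on the side-chain alkene are cut last, which leaves an alkyne between the ring and the quaternary carbon. Ring A is then opened across two bonds at once: the diene C=C that is exocyclic to ring B, and the σ bond between the ring-fusion CH and the CH that carries the side chain. The acyclic partner is cut at its alkenyl–alkenyl and alkynyl–alkynyl bonds.
2. Enabling feature: ring A is a cyclohexa-1,3-diene whose only two sp3 atoms are adjacent (the ring-fusion CH of ring B and the side-chain CH). This is the retron of a hexatriene 6π-electrocyclization in which the terminal C=C is the enol double bond of a ring-B ketone. A Suzuki–Miyaura coupling of the ring-B enol triflate with a (Z,Z)-dienyl boronate makes that triene, and it closes in the same flask.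
3. Forward order: ring B (cyclohexanone) is made first from a quinone monoketal by two copper-catalysed methyl additions, the second enolate being trapped as the triflate. The side chain follows (iridium-catalysed tert-(hydroxy)prenylation for the quaternary carbon, then alkyne and enoate). The fragments are joined by Cadiot–Chodkiewicz coupling, hydroxyl-directed trans-hydrostannation and Stille coupling; ring A forms last, in the key step. Oxidation, unmasking, trans-hydrostannation/C-methylation and ester cleavage finish the route.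
4. The side-chain alkene is carried through ring closure as an alkyne. It is small enough to sit "inside" the triene (required for the trans relation of the two new centres), it has no C–H for a [1,7]-shift, and it avoids a conjugated tetraene that would close by the 8π mode.
5. Stereochemistry: the two ring-B methyl centres come from catalyst-controlled conjugate additions (they are also the all-equatorial arrangement). The ring-fusion CH and the side-chain CH come from the disrotatory closure (trans by triene geometry, facial sense from the conformationally locked cis-dimethyl ring B). The quaternary carbon comes from the chiral iridium catalyst. Alkene geometries come from syn-bromoboration, two anti-hydrostannations and a Wittig olefination.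

Key step: step 14

Remark 1: in steps 1, 2 and 4 the enantiomer of the chiral ligand is taken to be the one that gives the configuration drawn; the sense of induction is to be fixed by the choice of ligand enantiomer.
Remark 2: the carbinol centres of 12 and of the 2-hydroxypropyl chain (from 22) are oxidised later, so their configuration is a matter of convenience; epoxide 9 is used as the racemate because its stereocentre is erased in the allyl-iridium intermediate.
Remark 3: ring locants in the names follow naphthalene numbering (C1 carries the side chain, C8a is the ring-fusion CH, C7 is the ring-B carbonyl or ketal carbon).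

**Step 1**
Reactants: 1 4,4-dimethoxycyclohexa-2,5-dien-1-one
Product: 3 (5S)-4,4-dimethoxy-5-methylcyclohex-2-en-1-one, via methylzinc dienolate 2 (not isolated)
Conditions: Me2Zn (1.3 equiv), Cu(OTf)2 (2 mol %), BINOL-derived bis(1-phenylethyl)amine phosphoramidite (4 mol %), toluene, −25 °C; aq. NH4Cl
Reagents that add atoms: dimethylzinc, C[Zn]C
Why: Copper/phosphoramidite-catalysed enantioselective conjugate addition of a dialkylzinc to a cyclohexadienone monoketal; the chiral copper complex selects one enantiotopic β-carbon/face of the achiral dienone and so sets the methyl-bearing centre, and the product stays as its zinc dienolate until work-up, which prevents a second addition.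

**Step 2**
Reactants: 3 (5S)-4,4-dimethoxy-5-methylcyclohex-2-en-1-one
Product: 5 (3R,5S)-4,4-dimethoxy-3,5-dimethylcyclohex-1-en-1-yl trifluoromethanesulfonate, via methylzinc enolate 4 (not isolated)
Conditions: Me2Zn (1.5 equiv), Cu(OTf)2 (2 mol %), enantiomeric phosphoramidite (4 mol %), toluene, −25 °C; then Tf2O (1.1 equiv), −78 to 0 °C
Reagents that add atoms: dimethylzinc, C[Zn]C; trifluoromethanesulfonic anhydride, O=S(=O)(OS(=O)(=O)C(F)(F)F)C(F)(F)F
Why: A second catalyst-controlled conjugate addition, run with the enantiomeric ligand so that the new methyl should enter cis to the first (catalyst control over the substrate's trans bias), followed by O-triflation of the regiodefined zinc enolate; the enol double bond is thereby fixed on the side of the second methyl, which makes the otherwise meso-related ring chiral.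

**Step 3**
Reactants: 6 propyne
Product: 8 2-[(Z)-2-bromoprop-1-en-1-yl]-4,4,5,5-tetramethyl-1,3,2-dioxaborolane, via dibromoborane 7 (not isolated)
Conditions: BBr3, CH2Cl2, −78 °C; then pinacol, −78 °C to rt
Reagents that add atoms: boron tribromide, BrB(Br)Br; pinacol, CC(C)(O)C(C)(C)O
Why: syn-Bromoboration of a terminal alkyne (boron to the terminal carbon, bromine to the internal carbon) followed by esterification; the syn addition fixes the Z geometry with Br and B cis.

**Step 4**
Reactants: 9 2-methyl-2-vinyloxirane (racemic); 10 ethanol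
Product: 12 (2R,3S)-2-ethenyl-2-methylbutane-1,3-diol, via acetaldehyde 11 (not isolated)
Conditions: preformed π-allyliridium C,O-benzoate catalyst from [Ir(cod)Cl]2, (R)-Tol-BINAP, 4-cyano-3-nitrobenzoic acid and allyl acetate (5 mol %), K3PO4 (5 mol %), ethanol (3 equiv), THF, 60 °C
Reagents that add atoms: none
Why: Iridium-catalysed redox-triggered carbonyl tert-(hydroxy)prenylation: the catalyst dehydrogenates ethanol to acetaldehyde, ionises the vinyl epoxide to a hydroxymethyl-substituted allyliridium species and adds it through its substituted terminus to the aldehyde, so the quaternary centre is set by the chiral bisphosphine–iridium complex.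

**Step 5**
Reactants: 12 (2R,3S)-2-ethenyl-2-methylbutane-1,3-diol
Product: 13 (2S,3R)-3-({[tert-butyl(dimethyl)silyl]oxy}methyl)-3-methylpent-4-en-2-ol
Conditions: TBSCl (1.05 equiv), imidazole, CH2Cl2, 0 °C
Reagents that add atoms: tert-butyldimethylsilyl chloride, CC(C)(C)[Si](C)(C)Cl
Why: Selective silylation of the primary hydroxyl over the secondary hydroxyl that is flanked by the quaternary carbon; no stereocentre is touched.

**Step 6**
Reactants: 13 (2S,3R)-3-({[tert-butyl(dimethyl)silyl]oxy}methyl)-3-methylpent-4-en-2-ol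
Product: 14 (3R)-3-({[tert-butyl(dimethyl)silyl]oxy}methyl)-3-methylpent-4-en-2-one
Conditions: Dess–Martin periodinane, CH2Cl2, rt
Reagents that add atoms: none
Why: Dess–Martin oxidation of the secondary alcohol to the methyl ketone; the α-carbon is quaternary, so neither epimerisation nor β-elimination of the silyloxy group is possible.

**Step 7**
Reactants: 14 (3R)-3-({[tert-butyl(dimethyl)silyl]oxy}methyl)-3-methylpent-4-en-2-one
Product: 18 tert-butyl{[(2S)-2-ethynyl-2-methylbut-3-en-1-yl]oxy}dimethylsilane, via lithium enolate 15 (not isolated), via enol phosphate 16 (not isolated), via lithium acetylide 17 (not isolated)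
Conditions: LiN(i-Pr)2 (1.1 equiv), THF, −78 °C; ClP(O)(OEt)2; then LiN(i-Pr)2 (2.3 equiv), −78 °C to rt; aq. NH4Cl
Reagents that add atoms: none
Why: Conversion of a methyl ketone into a terminal alkyne by O-phosphorylation of the enolate at its only enolisable position and base-induced elimination of the enol phosphate; the quaternary centre takes no part (its descriptor changes only through the priority rules).

**Step 8**
Reactants: 18 tert-butyl{[(2S)-2-ethynyl-2-methylbut-3-en-1-yl]oxy}dimethylsilane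
Product: 20 (2S)-2-({[tert-butyl(dimethyl)silyl]oxy}methyl)-2-methylbut-3-ynal, via ozonide 19 (not isolated)
Conditions: O3, CH2Cl2, −78 °C (stopped at the first trace of blue); then PPh3, −78 °C to rt
Reagents that add atoms: ozone, [O-][O+]=O
Why: Ozonolysis with reductive work-up; ozone reacts with the monosubstituted alkene far faster than with the terminal alkyne, and the aldehyde formed has no α-hydrogen.

**Step 9**
Reactants: 20 (2S)-2-({[tert-butyl(dimethyl)silyl]oxy}methyl)-2-methylbut-3-ynal
Product: 21 methyl (2E,4S)-4-({[tert-butyl(dimethyl)silyl]oxy}methyl)-4-methylhex-2-en-5-ynoate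
Conditions: Ph3P=CHCO2Me (1.5 equiv), toluene, 80 °C
Reagents that add atoms: methyl (triphenylphosphoranylidene)acetate, COC(=O)C=P(c1ccccc1)(c1ccccc1)c1ccccc1
Why: Wittig olefination with a stabilised ylide, which should give the (E)-enoate.

**Step 10**
Reactants: 22 (2S)-pent-4-yn-2-ol
Product: 23 (2S)-5-bromopent-4-yn-2-ol
Conditions: NBS (1.1 equiv), AgNO3 (10 mol %), acetone, rt
Reagents that add atoms: N-bromosuccinimide, O=C1CCC(=O)N1Br
Why: Silver-catalysed electrophilic bromination of a terminal alkyne; the free hydroxyl is tolerated.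

**Step 11**
Reactants: 21 methyl (2E,4S)-4-({[tert-butyl(dimethyl)silyl]oxy}methyl)-4-methylhex-2-en-5-ynoate; 23 (2S)-5-bromopent-4-yn-2-ol
Product: 24 methyl (2E,4S,10S)-4-({[tert-butyl(dimethyl)silyl]oxy}methyl)-10-hydroxy-4-methylundec-2-ene-5,7-diynoate
Conditions: CuCl (10 mol %), NH2OH·HCl (30 mol %), n-BuNH2 (30 % aq), CH2Cl2, 0 °C
Reagents that add atoms: none
Why: Cadiot–Chodkiewicz coupling of a terminal alkyne with a 1-bromoalkyne to the unsymmetrical 1,3-diyne; hydroxylamine keeps the copper monovalent and suppresses homocoupling, and the β-carbon of the enoate is shielded from the amine by the adjacent quaternary carbon.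

**Step 12**
Reactants: 24 methyl (2E,4S,10S)-4-({[tert-butyl(dimethyl)silyl]oxy}methyl)-10-hydroxy-4-methylundec-2-ene-5,7-diynoate
Product: 25 methyl (2E,4S,7Z,10S)-4-({[tert-butyl(dimethyl)silyl]oxy}methyl)-10-hydroxy-4-methyl-8-(tributylstannyl)undeca-2,7-dien-5-ynoate
Conditions: [Cp*RuCl]4 (2.5 mol %), Bu3SnH (1.05 equiv, slow addition), CH2Cl2, rt
Reagents that add atoms: tributyltin hydride, CCCC[SnH](CCCC)CCCC
Why: Ruthenium-catalysed hydroxyl-directed trans-hydrostannation: the hydrogen bond from the homopropargylic OH to the chloride on ruthenium should select the nearer triple bond and deliver tin to its proximal carbon, and the anti addition places tin cis to the remaining alkynyl group (7Z); the distal alkyne, flanked by the quaternary carbon and without a protic neighbour, should be left.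

**Step 13**
Reactants: 25 methyl (2E,4S,7Z,10S)-4-({[tert-butyl(dimethyl)silyl]oxy}methyl)-10-hydroxy-4-methyl-8-(tributylstannyl)undeca-2,7-dien-5-ynoate; 8 2-[(Z)-2-bromoprop-1-en-1-yl]-4,4,5,5-tetramethyl-1,3,2-dioxaborolane
Product: 26 methyl (2E,4S,7Z,10S)-4-({[tert-butyl(dimethyl)silyl]oxy}methyl)-10-hydroxy-4-methyl-8-[(1Z)-1-(4,4,5,5-tetramethyl-1,3,2-dioxaborolan-2-yl)prop-1-en-2-yl]undeca-2,7-dien-5-ynoate
Conditions: Pd(PPh3)4 (10 mol %), Cu(O2CC4H3S) (CuTC, 1.5 equiv), [NBu4][Ph2PO2] (1.6 equiv), DMF, rt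
Reagents that add atoms: none
Why: Stille coupling promoted by copper thiophenecarboxylate and phosphinate (base- and fluoride-free, so the pinacol boronate should stay intact) with retention at both alkenyl carbons, which gives the (Z,Z)-diene.

**Step 14**
Reactants: 26 methyl (2E,4S,7Z,10S)-4-({[tert-butyl(dimethyl)silyl]oxy}methyl)-10-hydroxy-4-methyl-8-[(1Z)-1-(4,4,5,5-tetramethyl-1,3,2-dioxaborolan-2-yl)prop-1-en-2-yl]undeca-2,7-dien-5-ynoate; 5 (3R,5S)-4,4-dimethoxy-3,5-dimethylcyclohex-1-en-1-yl trifluoromethanesulfonate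
Product: 28 methyl (2E,4S)-4-({[tert-butyl(dimethyl)silyl]oxy}methyl)-6-[(1R,6S,8R,8aR)-2-[(2S)-2-hydroxypropyl]-7,7-dimethoxy-3,6,8-trimethyl-1,5,6,7,8,8a-hexahydronaphthalen-1-yl]-4-methylhex-2-en-5-ynoate, via trienyne 27 (not isolated)
Conditions: Pd(dppf)Cl2 (5 mol %), K3PO4 (3 equiv), THF/H2O (10:1), 45 °C; then toluene, 100 °C, same flask
Reagents that add atoms: none
Why: Oxidative addition of zerovalent palladium into the C–OTf bond of 5, transmetalation of the alkenyl group of 26 and reductive elimination join the triflate carbon of ring B to the boron-bearing CH and give the (Z,Z)-trienyne 27; on heating, 27 should undergo a thermal disrotatory 6π-electrocyclization in which the ring-B alkene CH bonds to the alkynyl-bearing terminus, so that the coupled bond becomes the diene C=C exocyclic to ring B and the new σ bond closes ring A. The closest known reaction type is the Suzuki–Miyaura (or Stille) coupling/6π-electrocyclization cascade to cyclohexa-1,3-dienes. Ring A, a six-membered carbocycle, is closed in the 6π-electrocyclic mode. The trans relation of the two new sp3 centres follows from disrotation of a triene whose ring-B terminus carries its carbon substituent outside and whose other terminus carries the alkynyl group inside (Z); the absolute sense follows from ring B, whose cis-dimethyl groups hold the half-chair with both methyls equatorial, so that the rotation that lets ring B relax directly to the chair places the new bond equatorial and anti to the neighbouring methyl. The step needs periselectivity and torquoselectivity: the alkyne in place of the side-chain alkene removes the conjugated tetraene and with it the 8π closure, the inside substituent has no sp3 C–H for a [1,7]-hydrogen shift, and 100 °C lies below the onset of [1,5]-hydrogen shifts in cyclohexadienes.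

**Step 15**
Reactants: 28 methyl (2E,4S)-4-({[tert-butyl(dimethyl)silyl]oxy}methyl)-6-[(1R,6S,8R,8aR)-2-[(2S)-2-hydroxypropyl]-7,7-dimethoxy-3,6,8-trimethyl-1,5,6,7,8,8a-hexahydronaphthalen-1-yl]-4-methylhex-2-en-5-ynoate
Product: 29 methyl (2E,4S)-4-({[tert-butyl(dimethyl)silyl]oxy}methyl)-6-[(1R,6S,8R,8aR)-7,7-dimethoxy-3,6,8-trimethyl-2-(2-oxopropyl)-1,5,6,7,8,8a-hexahydronaphthalen-1-yl]-4-methylhex-2-en-5-ynoate
Conditions: Dess–Martin periodinane, pyridine, CH2Cl2, 0 °C to rt
Reagents that add atoms: none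
Why: Dess–Martin oxidation of the only free hydroxyl; the pyridine buffer should protect the ketal and the silyl ether and keep the new β,γ-unsaturated ketone out of conjugation.

**Step 16**
Reactants: 29 methyl (2E,4S)-4-({[tert-butyl(dimethyl)silyl]oxy}methyl)-6-[(1R,6S,8R,8aR)-7,7-dimethoxy-3,6,8-trimethyl-2-(2-oxopropyl)-1,5,6,7,8,8a-hexahydronaphthalen-1-yl]-4-methylhex-2-en-5-ynoate
Product: 30 methyl (2E,4S)-4-(hydroxymethyl)-4-methyl-6-[(1R,6S,8R,8aR)-3,6,8-trimethyl-7-oxo-2-(2-oxopropyl)-1,5,6,7,8,8a-hexahydronaphthalen-1-yl]hex-2-en-5-ynoate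
Conditions: HCl (1 M aq), THF, 0 °C to rt
Reagents that add atoms: water, O
Why: Acid hydrolysis of the dimethyl ketal and of the primary silyl ether in one step; the two α-methyl centres of the liberated ketone are the all-equatorial arrangement, so enolisation should not erode them.

**Step 17**
Reactants: 30 methyl (2E,4S)-4-(hydroxymethyl)-4-methyl-6-[(1R,6S,8R,8aR)-3,6,8-trimethyl-7-oxo-2-(2-oxopropyl)-1,5,6,7,8,8a-hexahydronaphthalen-1-yl]hex-2-en-5-ynoate
Product: 31 methyl (2E,4R,5Z)-4-(hydroxymethyl)-4-methyl-5-(tributylstannyl)-6-[(1R,6S,8R,8aR)-3,6,8-trimethyl-7-oxo-2-(2-oxopropyl)-1,5,6,7,8,8a-hexahydronaphthalen-1-yl]hexa-2,5-dienoate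
Conditions: [Cp*RuCl]4 (5 mol %), Bu3SnH (1.2 equiv), CH2Cl2, rt
Reagents that add atoms: tributyltin hydride, CCCC[SnH](CCCC)CCCC
Why: A second ruthenium-catalysed hydroxyl-directed trans-hydrostannation: the free CH2OH on the quaternary carbon is homopropargylic, so tin should go to the alkyne carbon next to the quaternary carbon and hydrogen anti to it on the ring side; ketones, the enoate and the tri- and tetrasubstituted ring alkenes are not expected to react.

**Step 18**
Reactants: 31 methyl (2E,4R,5Z)-4-(hydroxymethyl)-4-methyl-5-(tributylstannyl)-6-[(1R,6S,8R,8aR)-3,6,8-trimethyl-7-oxo-2-(2-oxopropyl)-1,5,6,7,8,8a-hexahydronaphthalen-1-yl]hexa-2,5-dienoate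
Product: 32 methyl (2E,4S,5E)-4-(hydroxymethyl)-4,5-dimethyl-6-[(1S,6S,8R,8aR)-3,6,8-trimethyl-7-oxo-2-(2-oxopropyl)-1,5,6,7,8,8a-hexahydronaphthalen-1-yl]hexa-2,5-dienoate
Conditions: MeI (10 equiv), Pd(PPh3)4 (15 mol %), Cu(O2CC4H3S) (CuTC, 1.5 equiv), [NBu4][Ph2PO2] (1.6 equiv), DMF, rt
Reagents that add atoms: iodomethane, CI
Why: Stille-type C-methylation of the alkenylstannane, assisted by the neighbouring hydroxyl, with retention of geometry; the net anti-hydromethylation of the alkyne gives the (E)-trisubstituted alkene.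

**Step 19**
Reactants: 32 methyl (2E,4S,5E)-4-(hydroxymethyl)-4,5-dimethyl-6-[(1S,6S,8R,8aR)-3,6,8-trimethyl-7-oxo-2-(2-oxopropyl)-1,5,6,7,8,8a-hexahydronaphthalen-1-yl]hexa-2,5-dienoate
Product: 34 (2E,4S,5E)-4-(hydroxymethyl)-4,5-dimethyl-6-[(1S,6S,8R,8aR)-3,6,8-trimethyl-7-oxo-2-(2-oxopropyl)-1,5,6,7,8,8a-hexahydronaphthalen-1-yl]hexa-2,5-dienoic acid, via trimethylstannyl ester 33 (not isolated)
Conditions: Me3SnOH (5 equiv), 1,2-dichloroethane, 70 °C; then 0.1 M HCl wash
Reagents that add atoms: trimethyltin hydroxide, C[Sn](C)(C)O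
Why: Nearly neutral methyl ester cleavage with trimethyltin hydroxide, chosen because hydroxide bases could move the β,γ-double bond of the 2-oxopropyl ketone into conjugation.

**Compound list**

1 | 4,4-dimethoxycyclohexa-2,5-dien-1-one | COC1(OC)C=CC(=O)C=C1 | starting material
2 | methyl{[(3S)-4,4-dimethoxy-3-methylcyclohexa-1,5-dien-1-yl]oxy}zinc | C[Zn]OC1=C[C@H](C)C(OC)(OC)C=C1 | intermediate (not isolated)
3 | (5S)-4,4-dimethoxy-5-methylcyclohex-2-en-1-one | O=C1C[C@H](C)C(OC)(OC)C=C1 | intermediate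
4 | methyl{[(3R,5S)-4,4-dimethoxy-3,5-dimethylcyclohex-1-en-1-yl]oxy}zinc | C[Zn]OC1=C[C@@H](C)C(OC)(OC)[C@@H](C)C1 | intermediate (not isolated)
5 | (3R,5S)-4,4-dimethoxy-3,5-dimethylcyclohex-1-en-1-yl trifluoromethanesulfonate | O=S(=O)(OC1=C[C@@H](C)C(OC)(OC)[C@@H](C)C1)C(F)(F)F | intermediate
6 | propyne | CC#C | starting material
7 | dibromo[(Z)-2-bromoprop-1-en-1-yl]borane | C/C(Br)=C/B(Br)Br | intermediate (not isolated)
8 | 2-[(Z)-2-bromoprop-1-en-1-yl]-4,4,5,5-tetramethyl-1,3,2-dioxaborolane | C/C(Br)=C/B1OC(C)(C)C(C)(C)O1 | intermediate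
9 | 2-methyl-2-vinyloxirane (racemic) | CC1(C=C)CO1 | starting material
10 | ethanol | CCO | starting material
11 | acetaldehyde | CC=O | intermediate (not isolated)
12 | (2R,3S)-2-ethenyl-2-methylbutane-1,3-diol | C[C@H](O)[C@](C)(C=C)CO | intermediate
13 | (2S,3R)-3-({[tert-butyl(dimethyl)silyl]oxy}methyl)-3-methylpent-4-en-2-ol | C[C@H](O)[C@](C)(C=C)CO[Si](C)(C)C(C)(C)C | intermediate
14 | (3R)-3-({[tert-butyl(dimethyl)silyl]oxy}methyl)-3-methylpent-4-en-2-one | CC(=O)[C@](C)(C=C)CO[Si](C)(C)C(C)(C)C | intermediate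
15 | lithium enolate of 14 (O-lithio, terminal CH2=) | [Li]OC(=C)[C@](C)(C=C)CO[Si](C)(C)C(C)(C)C | intermediate (not isolated)
16 | diethyl enol phosphate of 14 (penta-1,4-dien-2-yl phosphate, quaternary carbon unchanged) | C=C(OP(=O)(OCC)OCC)[C@](C)(C=C)CO[Si](C)(C)C(C)(C)C | intermediate (not isolated)
17 | lithium acetylide of 18 | [Li]C#C[C@](C)(C=C)CO[Si](C)(C)C(C)(C)C | intermediate (not isolated)
18 | tert-butyl{[(2S)-2-ethynyl-2-methylbut-3-en-1-yl]oxy}dimethylsilane | C#C[C@](C)(C=C)CO[Si](C)(C)C(C)(C)C | intermediate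
19 | secondary ozonide of 18 (3-substituted 1,2,4-trioxolane, mixture at the ring carbon) | C#C[C@](C)(C1OCOO1)CO[Si](C)(C)C(C)(C)C | intermediate (not isolated)
20 | (2S)-2-({[tert-butyl(dimethyl)silyl]oxy}methyl)-2-methylbut-3-ynal | C#C[C@](C)(C=O)CO[Si](C)(C)C(C)(C)C | intermediate
21 | methyl (2E,4S)-4-({[tert-butyl(dimethyl)silyl]oxy}methyl)-4-methylhex-2-en-5-ynoate | C#C[C@](C)(/C=C/C(=O)OC)CO[Si](C)(C)C(C)(C)C | intermediate
22 | (2S)-pent-4-yn-2-ol | C#CC[C@H](C)O | starting material
23 | (2S)-5-bromopent-4-yn-2-ol | BrC#CC[C@H](C)O | intermediate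
24 | methyl (2E,4S,10S)-4-({[tert-butyl(dimethyl)silyl]oxy}methyl)-10-hydroxy-4-methylundec-2-ene-5,7-diynoate | C[C@H](O)CC#CC#C[C@](C)(/C=C/C(=O)OC)CO[Si](C)(C)C(C)(C)C | intermediate
25 | methyl (2E,4S,7Z,10S)-4-({[tert-butyl(dimethyl)silyl]oxy}methyl)-10-hydroxy-4-methyl-8-(tributylstannyl)undeca-2,7-dien-5-ynoate | C[C@H](O)C/C(=C/C#C[C@](C)(/C=C/C(=O)OC)CO[Si](C)(C)C(C)(C)C)[Sn](CCCC)(CCCC)CCCC | intermediate
26 | methyl (2E,4S,7Z,10S)-4-({[tert-butyl(dimethyl)silyl]oxy}methyl)-10-hydroxy-4-methyl-8-[(1Z)-1-(4,4,5,5-tetramethyl-1,3,2-dioxaborolan-2-yl)prop-1-en-2-yl]undeca-2,7-dien-5-ynoate | C[C@H](O)C/C(=C/C#C[C@](C)(/C=C/C(=O)OC)CO[Si](C)(C)C(C)(C)C)/C(C)=C\B1OC(C)(C)C(C)(C)O1 | intermediate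
27 | methyl (2E,4S,7Z,10S)-4-({[tert-butyl(dimethyl)silyl]oxy}methyl)-8-{(1Z)-1-[(3R,5S)-4,4-dimethoxy-3,5-dimethylcyclohex-1-en-1-yl]prop-1-en-2-yl}-10-hydroxy-4-methylundeca-2,7-dien-5-ynoate | C[C@H](O)C/C(=C/C#C[C@](C)(/C=C/C(=O)OC)CO[Si](C)(C)C(C)(C)C)/C(C)=C\C1=C[C@@H](C)C(OC)(OC)[C@@H](C)C1 | intermediate (not isolated)
28 | methyl (2E,4S)-4-({[tert-butyl(dimethyl)silyl]oxy}methyl)-6-[(1R,6S,8R,8aR)-2-[(2S)-2-hydroxypropyl]-7,7-dimethoxy-3,6,8-trimethyl-1,5,6,7,8,8a-hexahydronaphthalen-1-yl]-4-methylhex-2-en-5-ynoate | C[C@H](O)CC1=C(C)C=C2C[C@H](C)C(OC)(OC)[C@H](C)[C@H]2[C@@H]1C#C[C@](C)(/C=C/C(=O)OC)CO[Si](C)(C)C(C)(C)C | intermediate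
29 | methyl (2E,4S)-4-({[tert-butyl(dimethyl)silyl]oxy}methyl)-6-[(1R,6S,8R,8aR)-7,7-dimethoxy-3,6,8-trimethyl-2-(2-oxopropyl)-1,5,6,7,8,8a-hexahydronaphthalen-1-yl]-4-methylhex-2-en-5-ynoate | CC(=O)CC1=C(C)C=C2C[C@H](C)C(OC)(OC)[C@H](C)[C@H]2[C@@H]1C#C[C@](C)(/C=C/C(=O)OC)CO[Si](C)(C)C(C)(C)C | intermediate
30 | methyl (2E,4S)-4-(hydroxymethyl)-4-methyl-6-[(1R,6S,8R,8aR)-3,6,8-trimethyl-7-oxo-2-(2-oxopropyl)-1,5,6,7,8,8a-hexahydronaphthalen-1-yl]hex-2-en-5-ynoate | CC(=O)CC1=C(C)C=C2C[C@H](C)C(=O)[C@H](C)[C@H]2[C@@H]1C#C[C@](C)(/C=C/C(=O)OC)CO | intermediate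
31 | methyl (2E,4R,5Z)-4-(hydroxymethyl)-4-methyl-5-(tributylstannyl)-6-[(1R,6S,8R,8aR)-3,6,8-trimethyl-7-oxo-2-(2-oxopropyl)-1,5,6,7,8,8a-hexahydronaphthalen-1-yl]hexa-2,5-dienoate | CC(=O)CC1=C(C)C=C2C[C@H](C)C(=O)[C@H](C)[C@H]2[C@@H]1/C=C(\[Sn](CCCC)(CCCC)CCCC)[C@](C)(/C=C/C(=O)OC)CO | intermediate
32 | methyl (2E,4S,5E)-4-(hydroxymethyl)-4,5-dimethyl-6-[(1S,6S,8R,8aR)-3,6,8-trimethyl-7-oxo-2-(2-oxopropyl)-1,5,6,7,8,8a-hexahydronaphthalen-1-yl]hexa-2,5-dienoate | CC(=O)CC1=C(C)C=C2C[C@H](C)C(=O)[C@H](C)[C@H]2[C@@H]1/C=C(\C)[C@](C)(/C=C/C(=O)OC)CO | intermediate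
33 | trimethylstannyl ester of 34 | CC(=O)CC1=C(C)C=C2C[C@H](C)C(=O)[C@H](C)[C@H]2[C@@H]1/C=C(\C)[C@](C)(/C=C/C(=O)O[Sn](C)(C)C)CO | intermediate (not isolated)
34 | (2E,4S,5E)-4-(hydroxymethyl)-4,5-dimethyl-6-[(1S,6S,8R,8aR)-3,6,8-trimethyl-7-oxo-2-(2-oxopropyl)-1,5,6,7,8,8a-hexahydronaphthalen-1-yl]hexa-2,5-dienoic acid | CC(=O)CC1=C(C)C=C2C[C@H](C)C(=O)[C@H](C)[C@H]2[C@@H]1/C=C(\C)[C@](C)(/C=C/C(=O)O)CO | target

**Totals**

Total step count: 19. Longest linear sequence: 15 steps (steps 4 to 9, then 11 to 19).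

**Steps most likely to fail**

Step 14. What may go wrong: slow transmetalation and competing protodeboronation at the hindered (Z)-alkenyl boronate, so that the triene is never assembled. The fallback reverses the polarity of the coupling; it sets out from 5 and 26 and comes back to the route at 28. Triflate 5 is converted by Miyaura borylation (bis(pinacolato)diboron, Pd(PPh3)2Cl2, PPh3, KOPh, toluene, 50 °C) into the unhindered nucleophile 2-[(3R,5S)-4,4-dimethoxy-3,5-dimethylcyclohex-1-en-1-yl]-4,4,5,5-tetramethyl-1,3,2-dioxaborolane F1. Boronate 26 is converted by iododeboronation with retention (I2, NaOH, THF/H2O, 0 °C) into the dienyl iodide, methyl (2E,4S,7Z,10S)-4-({[tert-butyl(dimethyl)silyl]oxy}methyl)-10-hydroxy-8-[(1Z)-1-iodoprop-1-en-2-yl]-4-methylundeca-2,7-dien-5-ynoate F2. Suzuki–Miyaura coupling of F1 with F2 (Pd(PPh3)4, K3PO4, THF/H2O, 45 °C), then heating in toluene at 100 °C, should give 28 through the same trienyne 27.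

Step 12. What may go wrong: loss of site or regiocontrol when tin hydride is added across a conjugated diyne (addition to the distal triple bond, double addition, or tin at the wrong carbon). The fallback attaches the second alkyne only after the trisubstituted alkene is in place; it sets out from 22 and comes back to the route at 26. Palladium-catalysed syn-silylstannation of 22 (Me3Si–SnBu3, Pd(PPh3)4, THF, 65 °C; tin internal, silicon terminal) gives (2S,4Z)-4-(tributylstannyl)-5-(trimethylsilyl)pent-4-en-2-ol F3. Stille coupling of F3 with 8 under the conditions of step 13 gives (2S,4Z)-4-[(1Z)-1-(4,4,5,5-tetramethyl-1,3,2-dioxaborolan-2-yl)prop-1-en-2-yl]-5-(trimethylsilyl)pent-4-en-2-ol F4. Iododesilylation with retention (N-iodosuccinimide, hexafluoroisopropanol, 0 °C) gives (2S,4Z)-5-iodo-4-[(1Z)-1-(4,4,5,5-tetramethyl-1,3,2-dioxaborolan-2-yl)prop-1-en-2-yl]pent-4-en-2-ol F5. Sonogashira coupling of F5 with alkyne 21 (Pd(PPh3)2Cl2, CuI, i-Pr2NH, THF, rt) should give 26.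

Step 18. What may go wrong: protodestannation outrunning methyl transfer at the alkenyl tin that is flanked by the quaternary carbon. The fallback turns the tin site into an electrophile; it sets out from 31 and comes back to the route at 32. Iododestannation with retention (I2, CH2Cl2, −78 to 0 °C) gives methyl (2E,4R,5Z)-4-(hydroxymethyl)-5-iodo-4-methyl-6-[(1R,6S,8R,8aR)-3,6,8-trimethyl-7-oxo-2-(2-oxopropyl)-1,5,6,7,8,8a-hexahydronaphthalen-1-yl]hexa-2,5-dienoate F6. Negishi coupling of F6 with MeZnCl (3 equiv, Pd(PPh3)4, THF, rt; organozinc halides tolerate the ketones) should give 32.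

**Further compounds**

F1 | step 14 | 2-[(3R,5S)-4,4-dimethoxy-3,5-dimethylcyclohex-1-en-1-yl]-4,4,5,5-tetramethyl-1,3,2-dioxaborolane | CC1(C)OB(OC1(C)C)C1=C[C@@H](C)C(OC)(OC)[C@@H](C)C1
F2 | step 14 | methyl (2E,4S,7Z,10S)-4-({[tert-butyl(dimethyl)silyl]oxy}methyl)-10-hydroxy-8-[(1Z)-1-iodoprop-1-en-2-yl]-4-methylundeca-2,7-dien-5-ynoate | C[C@H](O)C/C(=C/C#C[C@](C)(/C=C/C(=O)OC)CO[Si](C)(C)C(C)(C)C)/C(C)=C\I
F3 | step 12 | (2S,4Z)-4-(tributylstannyl)-5-(trimethylsilyl)pent-4-en-2-ol | C[C@H](O)C/C(=C/[Si](C)(C)C)[Sn](CCCC)(CCCC)CCCC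
F4 | step 12 | (2S,4Z)-4-[(1Z)-1-(4,4,5,5-tetramethyl-1,3,2-dioxaborolan-2-yl)prop-1-en-2-yl]-5-(trimethylsilyl)pent-4-en-2-ol | C[C@H](O)C/C(=C/[Si](C)(C)C)/C(C)=C\B1OC(C)(C)C(C)(C)O1
F5 | step 12 | (2S,4Z)-5-iodo-4-[(1Z)-1-(4,4,5,5-tetramethyl-1,3,2-dioxaborolan-2-yl)prop-1-en-2-yl]pent-4-en-2-ol | C[C@H](O)C/C(=C/I)/C(C)=C\B1OC(C)(C)C(C)(C)O1
F6 | step 18 | methyl (2E,4R,5Z)-4-(hydroxymethyl)-5-iodo-4-methyl-6-[(1R,6S,8R,8aR)-3,6,8-trimethyl-7-oxo-2-(2-oxopropyl)-1,5,6,7,8,8a-hexahydronaphthalen-1-yl]hexa-2,5-dienoate | CC(=O)CC1=C(C)C=C2C[C@H](C)C(=O)[C@H](C)[C@H]2[C@@H]1/C=C(\I)[C@](C)(/C=C/C(=O)OC)CO
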